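Everything rests on an intramolecular Diels–Alder disconnection of ring B: the ring-fusion bond C5–C10 and the C8–C9 bond are cut together, with the C7=C8 alkene first moved to C6=C7. The feature exploited is the cyclohexene ring B carrying the quaternary C10 methyl cis to the C9 CH2O arm, which maps onto an (E)-3-methyl-2-enoyl dienophile. The precursor is an open-chain (2E,8E,10E)-trienoyl oxazolidinone whose C1–C4 chain is the tether. One cycloaddition closes rings A and B, builds quaternary C10 and sets C5, C9 and C10 (with a transient C8 centre). A ruthenium hydride then walks the alkene to C7=C8, and Mitsunobu esterification with caffeic acid completes the target.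

Key step: step 7

Remark: the bicyclic core is numbered as in drimanes (ring A: C1–C5 and C10; ring B: C5–C10; C11 is the CH2O carbon on C9, C12 the methyl carbon on C8). The (E)-selective enol triflate formation in step 3 is taken to follow the known behaviour of non-chelated β-keto ester enolates.

Step 1
Reactants: 1 2,2-dimethylpent-4-enal
Product: 2 (1E)-1-iodo-3,3-dimethylhexa-1,5-diene
Conditions: CrCl2, CHI3, THF, 0 °C → rt
Reagents that add atoms: iodoform, IC(I)I
Why: Takai olefination: the geminal dichromium species from CHI3 adds to the non-enolisable aldehyde and eliminates to the (E)-vinyl iodide, the terminal alkene being inert.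

Step 2
Reactants: 2 (1E)-1-iodo-3,3-dimethylhexa-1,5-diene; 3 (E)-prop-1-en-1-ylboronic acid
Product: 4 (5E,7E)-4,4-dimethylnona-1,5,7-triene
Conditions: Pd(PPh3)4 (cat.), K2CO3, THF/H2O, 50 °C
Reagents that add atoms: none
Why: Suzuki–Miyaura coupling proceeds with retention at both sp2 carbons, so the (E,E)-diene geometry is fixed by the two partners.

Step 3
Reactants: 5 methyl acetoacetate
Product: 6 methyl (2E)-3-{[(trifluoromethyl)sulfonyl]oxy}but-2-enoate
Conditions: Tf2O, aq. Me4NOH, hexanes, 5 °C
Reagents that add atoms: trifluoromethanesulfonic anhydride, O=S(=O)(OS(=O)(=O)C(F)(F)F)C(F)(F)F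
Why: O-triflation of the non-chelated tetramethylammonium enolate (stereoselective enol triflate formation of a β-keto ester) should place the triflate trans to the ester.

Step 4
Reactants: 4 (5E,7E)-4,4-dimethylnona-1,5,7-triene; 6 methyl (2E)-3-{[(trifluoromethyl)sulfonyl]oxy}but-2-enoate
Product: 8 methyl (2E,8E,10E)-3,7,7-trimethyldodeca-2,8,10-trienoate, via alkylborane 7 (not isolated)
Conditions: 9-BBN-H (1.0 equiv), THF, 0 °C → rt; then 6, PdCl2(dppf) (cat.), K3PO4, DMF/H2O, rt → 50 °C
Reagents that add atoms: 9-borabicyclo[3.3.1]nonane (9-BBN-H), B1C2CCCC1CCC2 (its boron and carbons stay in intermediate 7 only)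
Why: 9-BBN hydroborates the monosubstituted terminal alkene far faster than the 1,2-disubstituted conjugated diene, and the B-alkyl Suzuki–Miyaura coupling with the enol triflate occurs with retention to give the (E)-3-methyl-2-enoate.

Step 5
Reactants: 8 methyl (2E,8E,10E)-3,7,7-trimethyldodeca-2,8,10-trienoate
Product: 9 (2E,8E,10E)-3,7,7-trimethyldodeca-2,8,10-trienoic acid
Conditions: LiOH, THF/MeOH/H2O, 50 °C; then aq. HCl
Reagents that add atoms: lithium hydroxide, [Li+].[OH-]
Why: Ester saponification leaves the trisubstituted (E)-enoate and the diene untouched.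

Step 6
Reactants: 9 (2E,8E,10E)-3,7,7-trimethyldodeca-2,8,10-trienoic acid; 10 (S)-4-benzyloxazolidin-2-one
Product: 12 (S)-4-benzyl-3-[(2E,8E,10E)-3,7,7-trimethyldodeca-2,8,10-trienoyl]oxazolidin-2-one, via mixed pivalic anhydride 11 (not isolated)
Conditions: PivCl, Et3N, THF, −20 °C; then LiCl, 10, −20 °C → rt
Reagents that add atoms: pivaloyl chloride, CC(C)(C)C(Cl)=O (its atoms stay in intermediate 11 only)
Why: LiCl-promoted N-acylation of the oxazolidinone by the mixed anhydride occurs at the less hindered enoyl carbonyl and at low temperature should not disturb the E-enoate.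

Step 7
Reactants: 12 (S)-4-benzyl-3-[(2E,8E,10E)-3,7,7-trimethyldodeca-2,8,10-trienoyl]oxazolidin-2-one
Product: 13 (S)-4-benzyl-3-{[(1S,2S,4aS,8aS)-2,5,5,8a-tetramethyl-1,2,4a,5,6,7,8,8a-octahydronaphthalen-1-yl]carbonyl}oxazolidin-2-one
Conditions: Me2AlCl (1.5 equiv), CH2Cl2, −30 → 0 °C
Reagents that add atoms: none
Why: Me2AlCl converts the imide into the cationic bidentate aluminium chelate with an s-cis enoyl unit, and this activated dienophile adds to the tethered (E,E)-diene in a concerted, asynchronous [4+2] cycloaddition; the closest known reaction type is the Lewis-acid-promoted asymmetric intramolecular Diels–Alder reaction of N-trienoyl oxazolidinones. Ring A closes in the fused type 1 mode through the four-carbon tether C1–C4 as the C5–C10 bond forms, and ring B closes as the cyclohexene of the cycloaddition through C5–C10 and C8–C9, the tether fixing the regiochemistry. C9 and C10 are set relative to each other by suprafacial addition to the E-enoyl unit, which places the C10 methyl cis to the C9 acyl group. C5 and C8 follow from the carbonyl-endo, tether-exo chair-like transition state, which gives the trans ring fusion (H5 anti to the C10 methyl) and, from the E,E-diene, the C8 methyl cis to the acyl group. The absolute sense comes from the benzyl group of the (S)-auxiliary, which covers the C9 Re face of the chelate so that the diene adds to the C9 Si face and gives (5S,9S,10S). The step needs endo over exo and one π-face; chelation, the locked s-cis enoyl geometry and the benzyl shield should secure both, while the β,β-disubstituted dienophile and the axial methyl contacts make rate and endo control the main risk.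

Step 8
Reactants: 13 (S)-4-benzyl-3-{[(1S,2S,4aS,8aS)-2,5,5,8a-tetramethyl-1,2,4a,5,6,7,8,8a-octahydronaphthalen-1-yl]carbonyl}oxazolidin-2-one
Product: 14 [(1S,2S,4aS,8aS)-2,5,5,8a-tetramethyl-1,2,4a,5,6,7,8,8a-octahydronaphthalen-1-yl]methanol
Conditions: LiBH4, MeOH (1 equiv), Et2O, 0 °C → rt
Reagents that add atoms: none
Why: Reductive cleavage of the N-acyl oxazolidinone by hydride attack at the exocyclic carbonyl gives the primary alcohol and releases the auxiliary without touching a stereocentre.

Step 9
Reactants: 14 [(1S,2S,4aS,8aS)-2,5,5,8a-tetramethyl-1,2,4a,5,6,7,8,8a-octahydronaphthalen-1-yl]methanol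
Product: 15 (−)-drimenol, [(1S,4aS,8aS)-2,5,5,8a-tetramethyl-1,4,4a,5,6,7,8,8a-octahydronaphthalen-1-yl]methanol
Conditions: RuHCl(CO)(PPh3)3 (cat.), toluene, 90 °C
Reagents that add atoms: none
Why: Olefin isomerisation by hydrometalation and β-hydride elimination: the ruthenium hydride should add to C6=C7 from the open α face with the metal on C7 (C6 is screened by C5 and the C4 methyls) and lose the syn H8, giving the trisubstituted C7=C8 alkene and relieving the 1,3-diaxial strain between the C8 and C10 methyls, while further migration would need a tertiary alkylruthenium and C5, C9 and C10 are untouched.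

Step 10
Reactants: 15 (−)-drimenol; 16 caffeic acid, (2E)-3-(3,4-dihydroxyphenyl)prop-2-enoic acid
Product: 17 [(1S,4aS,8aS)-2,5,5,8a-tetramethyl-1,4,4a,5,6,7,8,8a-octahydronaphthalen-1-yl]methyl (2E)-3-(3,4-dihydroxyphenyl)prop-2-enoate
Conditions: PPh3, DIAD, THF, 0 °C → rt
Reagents that add atoms: none
Why: Mitsunobu esterification: the alkoxyphosphonium of the primary C11 alcohol is displaced by the carboxylate, which is far more acidic than the catechol hydroxyls (chemoselective esterification of a phenolic acid), and neither the E-cinnamate nor a stereocentre is affected.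

Compound list
1 | 2,2-dimethylpent-4-enal | C=CCC(C)(C)C=O | starting material
2 | (1E)-1-iodo-3,3-dimethylhexa-1,5-diene | C=CCC(C)(C)/C=C/I | intermediate
3 | (E)-prop-1-en-1-ylboronic acid | C/C=C/B(O)O | starting material
4 | (5E,7E)-4,4-dimethylnona-1,5,7-triene | C=CCC(C)(C)/C=C/C=C/C | intermediate
5 | methyl acetoacetate | CC(=O)CC(=O)OC | starting material
6 | methyl (2E)-3-{[(trifluoromethyl)sulfonyl]oxy}but-2-enoate | COC(=O)/C=C(\C)OS(=O)(=O)C(F)(F)F | intermediate
7 | 9-[(5E,7E)-4,4-dimethylnona-5,7-dien-1-yl]-9-borabicyclo[3.3.1]nonane | C/C=C/C=C/C(C)(C)CCCB1C2CCCC1CCC2 | intermediate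
8 | methyl (2E,8E,10E)-3,7,7-trimethyldodeca-2,8,10-trienoate | COC(=O)/C=C(\C)CCCC(C)(C)/C=C/C=C/C | intermediate
9 | (2E,8E,10E)-3,7,7-trimethyldodeca-2,8,10-trienoic acid | OC(=O)/C=C(\C)CCCC(C)(C)/C=C/C=C/C | intermediate
10 | (S)-4-benzyloxazolidin-2-one | O=C1N[C@@H](Cc2ccccc2)CO1 | starting material
11 | 2,2-dimethylpropanoic (2E,8E,10E)-3,7,7-trimethyldodeca-2,8,10-trienoic anhydride | CC(C)(C)C(=O)OC(=O)/C=C(\C)CCCC(C)(C)/C=C/C=C/C | intermediate
12 | (S)-4-benzyl-3-[(2E,8E,10E)-3,7,7-trimethyldodeca-2,8,10-trienoyl]oxazolidin-2-one | O=C(/C=C(\C)CCCC(C)(C)/C=C/C=C/C)N1[C@@H](Cc2ccccc2)COC1=O | intermediate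
13 | (S)-4-benzyl-3-{[(1S,2S,4aS,8aS)-2,5,5,8a-tetramethyl-1,2,4a,5,6,7,8,8a-octahydronaphthalen-1-yl]carbonyl}oxazolidin-2-one | C[C@H]1C=C[C@H]2C(C)(C)CCC[C@]2(C)[C@H]1C(=O)N1[C@@H](Cc2ccccc2)COC1=O | intermediate
14 | [(1S,2S,4aS,8aS)-2,5,5,8a-tetramethyl-1,2,4a,5,6,7,8,8a-octahydronaphthalen-1-yl]methanol | C[C@H]1C=C[C@H]2C(C)(C)CCC[C@]2(C)[C@H]1CO | intermediate
15 | (−)-drimenol, [(1S,4aS,8aS)-2,5,5,8a-tetramethyl-1,4,4a,5,6,7,8,8a-octahydronaphthalen-1-yl]methanol | CC1=CC[C@H]2C(C)(C)CCC[C@]2(C)[C@H]1CO | intermediate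
16 | caffeic acid, (2E)-3-(3,4-dihydroxyphenyl)prop-2-enoic acid | OC(=O)/C=C/c1ccc(O)c(O)c1 | starting material
17 | [(1S,4aS,8aS)-2,5,5,8a-tetramethyl-1,4,4a,5,6,7,8,8a-octahydronaphthalen-1-yl]methyl (2E)-3-(3,4-dihydroxyphenyl)prop-2-enoate | CC1=CC[C@H]2C(C)(C)CCC[C@]2(C)[C@H]1COC(=O)/C=C/c1ccc(O)c(O)c1 | target

Total step count: 10. Longest linear sequence: 9 steps (steps 1, 2, 4, 5, 6, 7, 8, 9, 10).

Steps most likely to fail

1. Step 7. The cycloaddition may be too slow, because the dienophile is β,β-disubstituted and the C5–C10 bond forms beside the C4 gem-dimethyl group. It may also lose endo (trans-fusion) control, because the axial C10 methyl meets the axial C4 methyl and the C8 methyl in the trans-fused transition state. The fallback replaces the auxiliary and Lewis acid by iminium catalysis and sets out from ester 8. Reduction with i-Bu2AlH in CH2Cl2 at −78 °C should give (2E,8E,10E)-3,7,7-trimethyldodeca-2,8,10-trien-1-ol F1, and MnO2 in CH2Cl2 should oxidise it to (2E,8E,10E)-3,7,7-trimethyldodeca-2,8,10-trienal F2. This enal would be cyclised with (2S,5S)-5-benzyl-2-tert-butyl-3-methylimidazolidin-4-one trifluoroacetate (cat.) in MeCN/H2O; this catalyst enantiomer should shield the C9 Re face of the (E)-iminium ion. The expected product is (1S,2S,4aS,8aS)-2,5,5,8a-tetramethyl-1,2,4a,5,6,7,8,8a-octahydronaphthalene-1-carbaldehyde F3. Reduction with NaBH4 in MeOH comes back to the route at alcohol 14.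

2. Step 9. The hydride may walk toward C5 or on to the tetrasubstituted C8=C9 position, or the migration may stall, so positional selectivity is the concern. The fallback goes through a conjugated dienoate and a reductive deconjugation, and sets out from imide 13. Methanolysis with MeOMgBr in MeOH/CH2Cl2 should give methyl (1S,2S,4aS,8aS)-2,5,5,8a-tetramethyl-1,2,4a,5,6,7,8,8a-octahydronaphthalene-1-carboxylate F4. Enolisation with LDA and trapping with PhSeBr on the α face should give methyl (1R,2S,4aS,8aS)-2,5,5,8a-tetramethyl-1-(phenylselanyl)-1,2,4a,5,6,7,8,8a-octahydronaphthalene-1-carboxylate F5. Oxidation with H2O2 and syn elimination, for which only H8 is available, should give methyl (4aS,8aS)-2,5,5,8a-tetramethyl-4a,5,6,7,8,8a-hexahydronaphthalene-1-carboxylate F6. Birch-type 1,6-reduction (Li, NH3, t-BuOH, then NH4Cl), with kinetic protonation of the dienolate at C9 from the α face, should give methyl (1S,4aS,8aS)-2,5,5,8a-tetramethyl-1,4,4a,5,6,7,8,8a-octahydronaphthalene-1-carboxylate F7. Reduction with LiAlH4 comes back to the route at drimenol 15.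

3. Step 10. The free catechol may be O-alkylated or lead to oligomers, and displacement at the β-branched C11 carbon may be slow. The fallback builds the cinnamate by condensation instead and sets out from drimenol 15. Heating with Meldrum's acid in toluene at 100 °C should give 3-{[(1S,4aS,8aS)-2,5,5,8a-tetramethyl-1,4,4a,5,6,7,8,8a-octahydronaphthalen-1-yl]methoxy}-3-oxopropanoic acid F8. Knoevenagel–Doebner condensation with 3,4-dihydroxybenzaldehyde (pyridine, piperidine cat., 60 °C), decarboxylative and E-selective, comes back to the route at target 17.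

Further compounds
F1 | step 7 | (2E,8E,10E)-3,7,7-trimethyldodeca-2,8,10-trien-1-ol | OC/C=C(\C)CCCC(C)(C)/C=C/C=C/C
F2 | step 7 | (2E,8E,10E)-3,7,7-trimethyldodeca-2,8,10-trienal | O=C/C=C(\C)CCCC(C)(C)/C=C/C=C/C
F3 | step 7 | (1S,2S,4aS,8aS)-2,5,5,8a-tetramethyl-1,2,4a,5,6,7,8,8a-octahydronaphthalene-1-carbaldehyde | C[C@H]1C=C[C@H]2C(C)(C)CCC[C@]2(C)[C@H]1C=O
F4 | step 9 | methyl (1S,2S,4aS,8aS)-2,5,5,8a-tetramethyl-1,2,4a,5,6,7,8,8a-octahydronaphthalene-1-carboxylate | C[C@H]1C=C[C@H]2C(C)(C)CCC[C@]2(C)[C@H]1C(=O)OC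
F5 | step 9 | methyl (1R,2S,4aS,8aS)-2,5,5,8a-tetramethyl-1-(phenylselanyl)-1,2,4a,5,6,7,8,8a-octahydronaphthalene-1-carboxylate | C[C@H]1C=C[C@H]2C(C)(C)CCC[C@]2(C)[C@@]1([Se]c1ccccc1)C(=O)OC
F6 | step 9 | methyl (4aS,8aS)-2,5,5,8a-tetramethyl-4a,5,6,7,8,8a-hexahydronaphthalene-1-carboxylate | CC=1C=C[C@H]2C(C)(C)CCC[C@]2(C)C=1C(=O)OC
F7 | step 9 | methyl (1S,4aS,8aS)-2,5,5,8a-tetramethyl-1,4,4a,5,6,7,8,8a-octahydronaphthalene-1-carboxylate | CC1=CC[C@H]2C(C)(C)CCC[C@]2(C)[C@H]1C(=O)OC
F8 | step 10 | 3-{[(1S,4aS,8aS)-2,5,5,8a-tetramethyl-1,4,4a,5,6,7,8,8a-octahydronaphthalen-1-yl]methoxy}-3-oxopropanoic acid | CC1=CC[C@H]2C(C)(C)CCC[C@]2(C)[C@H]1COC(=O)CC(=O)O
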